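The route rests on cutting the aryl ether bond O1–C8a of the dihydropyran ring. Ring A is carried as a plain 4-hydroxybenzyl group and then dearomatised at C4a to a para-quinol that still bears the free C2 alcohol. The key step exploits the fact that C8a lies meta to the C7 hydroxyl and ortho to C4a, so it is a β-carbon of that dienone. Under acid the C2 alcohol adds to it (6-exo oxa-Michael), loss of water across C4a–C8a restores ring A as the 7-hydroxychroman, and the ring B MOM ether is cleaved, giving the target directly. C3 is set earlier by Evans benzylation of a ring B arylacetyl oxazolidinone.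

Key step: step 12

Remark: the only stereocentre, C3 of the chroman, is read from the SMILES as S (CIP order C2 > C1' > C4 > H). Chroman numbering (O1, C2, C3, C4, C4a–C8a) is used for rings A and C, primed numbers for ring B.

**Step 1**
Reactants: 1 2,6-dimethoxyphenol
Product: 2 1,3-dimethoxy-2-(methoxymethoxy)benzene
Conditions: NaH, MOMCl, DMF, 0 → 23 °C
Reagents that add atoms: chloromethyl methyl ether (MOMCl), COCCl
Why: Williamson-type O-alkylation of the sodium phenoxide with the reactive α-chloro ether masks the flanked phenol as a MOM acetal, which should survive organolithiums, enolates and hydride and come off with acid at the end.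

**Step 2**
Reactants: 2 1,3-dimethoxy-2-(methoxymethoxy)benzene
Product: 3 1-bromo-2,4-dimethoxy-3-(methoxymethoxy)benzene
Conditions: NBS, MeCN, 0 → 23 °C
Reagents that add atoms: N-bromosuccinimide (NBS), O=C1CCC(=O)N1Br
Why: electrophilic aromatic bromination should go ortho to one methoxy and para to the other, as in 1,2,3-trialkoxybenzenes generally, because the twisted central oxygen activates its own para position only weakly.

**Step 3**
Reactants: 3 1-bromo-2,4-dimethoxy-3-(methoxymethoxy)benzene; 4 prenylboronic acid pinacol ester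
Product: 5 1,3-dimethoxy-2-(methoxymethoxy)-4-(2-methylbut-3-en-2-yl)benzene
Conditions: PdCl2(dtbpf) (3 mol %; dtbpf = 1,1'-bis(di-tert-butylphosphino)ferrocene), K3PO4, THF/H2O, 60 °C
Reagents that add atoms: none
Why: γ-selective Suzuki–Miyaura allylation, in which SE2' transmetalation puts palladium on the dimethyl-substituted carbon and a chelating bisphosphine that blocks σ–π–σ isomerisation should let reductive elimination give the 1,1-dimethylallyl arene.

**Step 4**
Reactants: 5 1,3-dimethoxy-2-(methoxymethoxy)-4-(2-methylbut-3-en-2-yl)benzene; 6 oxirane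
Product: 8 2-[2,4-dimethoxy-3-(methoxymethoxy)-5-(2-methylbut-3-en-2-yl)phenyl]ethan-1-ol, via aryllithium 7 (not isolated)
Conditions: n-BuLi, TMEDA, THF, 0 °C; then oxirane, −78 → 23 °C; H2O
Reagents that add atoms: none
Why: directed ortho-metalation next to the only methoxy group that still has a free ortho position gives the aryllithium, which opens oxirane by SN2 to the 2-arylethanol.

**Step 5**
Reactants: 8 2-[2,4-dimethoxy-3-(methoxymethoxy)-5-(2-methylbut-3-en-2-yl)phenyl]ethan-1-ol
Product: 9 [2,4-dimethoxy-3-(methoxymethoxy)-5-(2-methylbut-3-en-2-yl)phenyl]acetic acid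
Conditions: TEMPO (cat.), PhI(OAc)2, MeCN/H2O, 23 °C
Reagents that add atoms: water, O
Why: nitroxyl-catalysed oxidation takes the primary alcohol through the aldehyde hydrate to the acid and should leave the terminal alkene, the acetal and the electron-rich ring alone.

**Step 6**
Reactants: 9 [2,4-dimethoxy-3-(methoxymethoxy)-5-(2-methylbut-3-en-2-yl)phenyl]acetic acid; 10 (4S)-4-benzyl-1,3-oxazolidin-2-one
Product: 12 (4S)-4-benzyl-3-{[2,4-dimethoxy-3-(methoxymethoxy)-5-(2-methylbut-3-en-2-yl)phenyl]acetyl}-1,3-oxazolidin-2-one, via mixed pivalic anhydride 11 (not isolated)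
Conditions: PivCl, Et3N, THF, −20 °C; then 10, LiCl, −20 → 23 °C
Reagents that add atoms: none
Why: N-acylation of the Evans auxiliary through the mixed anhydride, with LiCl/Et3N activating the oxazolidinone, is the standard entry to arylacetyl imides.

**Step 7**
Reactants: 13 4-methylphenol
Product: 14 4-methylphenyl 2,2-dimethylpropanoate
Conditions: PivCl, Et3N, DMAP (cat.), CH2Cl2, 0 → 23 °C
Reagents that add atoms: pivaloyl chloride (PivCl), CC(C)(C)C(=O)Cl
Why: DMAP-catalysed acylation gives a hindered aryl ester that should resist the enolate of step 9 yet fall to LiAlH4 together with the auxiliary.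

**Step 8**
Reactants: 14 4-methylphenyl 2,2-dimethylpropanoate
Product: 15 4-(bromomethyl)phenyl 2,2-dimethylpropanoate
Conditions: NBS, AIBN (cat.), PhCF3, 85 °C
Reagents that add atoms: N-bromosuccinimide (NBS), O=C1CCC(=O)N1Br
Why: Wohl–Ziegler radical bromination at the benzylic methyl gives the benzyl bromide, the acyloxy group damping ring bromination.

**Step 9**
Reactants: 12 (4S)-4-benzyl-3-{[2,4-dimethoxy-3-(methoxymethoxy)-5-(2-methylbut-3-en-2-yl)phenyl]acetyl}-1,3-oxazolidin-2-one; 15 4-(bromomethyl)phenyl 2,2-dimethylpropanoate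
Product: 17 (4S)-4-benzyl-3-{(2S)-2-[2,4-dimethoxy-3-(methoxymethoxy)-5-(2-methylbut-3-en-2-yl)phenyl]-3-[4-(2,2-dimethylpropanoyloxy)phenyl]propanoyl}-1,3-oxazolidin-2-one, via sodium enolate 16 (not isolated)
Conditions: NaN(SiMe3)2, THF, −78 °C; then 15, −78 → −30 °C; AcOH
Reagents that add atoms: none
Why: Evans asymmetric alkylation, in which the chelated sodium Z-enolate is benzylated on the face opposite the C4 benzyl group of the (4S)-auxiliary, sets the future C3 as S (CIP order C=O > aryl > CH2Ar > H).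

**Step 10**
Reactants: 17 the alkylated imide
Product: 18 4-{(2S)-2-[2,4-dimethoxy-3-(methoxymethoxy)-5-(2-methylbut-3-en-2-yl)phenyl]-3-hydroxypropyl}phenol
Conditions: LiAlH4, THF, 0 °C; aq NaOH work-up
Reagents that add atoms: none
Why: hydride reduction cleaves the imide to the primary alcohol with release of the auxiliary and reduces the aryl pivalate to the free phenol in the same operation, the stereocentre ending next to a CH2OH group where it can no longer epimerise.

**Step 11**
Reactants: 18 4-{(2S)-2-[2,4-dimethoxy-3-(methoxymethoxy)-5-(2-methylbut-3-en-2-yl)phenyl]-3-hydroxypropyl}phenol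
Product: 20 4-{(2S)-2-[2,4-dimethoxy-3-(methoxymethoxy)-5-(2-methylbut-3-en-2-yl)phenyl]-3-hydroxypropyl}-4-hydroxycyclohexa-2,5-dien-1-one, via para-peroxyquinol 19 (not isolated)
Conditions: Oxone (2KHSO5·KHSO4·K2SO4), NaHCO3, MeCN/H2O, 23 °C; then Me2S, 0 → 23 °C
Reagents that add atoms: potassium peroxymonosulfate (the oxidant in Oxone), [K+].[O-]S(=O)(=O)OO
Why: oxidative dearomatisation by singlet oxygen generated from peroxymonosulfate in bicarbonate adds oxygen para to the phenolate, and sulfide reduction of the hydroperoxide gives the para-quinol; since no phenoxenium ion is formed the free alcohol cannot spirocyclise at C4a, and the MOM-capped ring B and the vinyl group (no allylic hydrogen) should be spared.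

**Step 12**
Reactants: 20 the para-quinol
Product: 23 (3S)-3-[3-hydroxy-2,4-dimethoxy-5-(2-methylbut-3-en-2-yl)phenyl]-3,4-dihydro-2H-chromen-7-ol, via oxa-Michael adduct 21 (not isolated), via MOM ether 22 (not isolated)
Conditions: TsOH·H2O (20 mol %), ClCH2CH2Cl, 23 → 60 °C; then MeOH, HCl, 45 °C
Reagents that add atoms: none
Why: Acid activates the cross-conjugated dienone, the C2 hydroxyl adds to a β-carbon to form the O1–C8a bond and the cis-fused 4a-hydroxy-hexahydrochromen-7-one 21, acid-promoted loss of the tertiary 4a-hydroxyl with the 8a-hydrogen gives the 2,4-dienone that tautomerises to the phenol 22, and methanolic HCl then cleaves the MOM acetal. The closest known reaction types are the acid-catalysed intramolecular oxa-Michael cyclisation of 4-(hydroxyalkyl) para-quinols, the conjugate addition–dehydrative rearomatisation that turns para-alkylphenols into meta-substituted phenols, and the acid dehydration of 4-hydroxycyclohexenones to phenols. Ring C is closed in the 6-exo-trig mode. No permanent stereocentre is created: the transient ring-fusion centres C4a and C8a vanish on aromatisation, and C3, which has no acidifying neighbour, should pass through unchanged. The step needs O-cyclisation to outrun the 1,2-alkyl shift of the protonated quinol and Friedel–Crafts attack by ring B; the three-atom tether holds the hydroxyl over the β-carbon, and because both β-carbons of the symmetric dienone lead to the same arene, the oxygen can only end up at C8a, meta to the C7 hydroxyl.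

**Compound list**

1 | 2,6-dimethoxyphenol | COc1cccc(OC)c1O | starting material
2 | 1,3-dimethoxy-2-(methoxymethoxy)benzene | COCOc1c(OC)cccc1OC | intermediate
3 | 1-bromo-2,4-dimethoxy-3-(methoxymethoxy)benzene | COCOc1c(OC)ccc(Br)c1OC | intermediate
4 | prenylboronic acid pinacol ester, 4,4,5,5-tetramethyl-2-(3-methylbut-2-en-1-yl)-1,3,2-dioxaborolane | CC(C)=CCB1OC(C)(C)C(C)(C)O1 | starting material
5 | 1,3-dimethoxy-2-(methoxymethoxy)-4-(2-methylbut-3-en-2-yl)benzene | C=CC(C)(C)c1ccc(OC)c(OCOC)c1OC | intermediate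
6 | oxirane | C1CO1 | starting material
7 | [2,4-dimethoxy-3-(methoxymethoxy)-5-(2-methylbut-3-en-2-yl)phenyl]lithium | [Li]c1cc(C(C)(C)C=C)c(OC)c(OCOC)c1OC | intermediate (not isolated)
8 | 2-[2,4-dimethoxy-3-(methoxymethoxy)-5-(2-methylbut-3-en-2-yl)phenyl]ethan-1-ol | OCCc1cc(C(C)(C)C=C)c(OC)c(OCOC)c1OC | intermediate
9 | [2,4-dimethoxy-3-(methoxymethoxy)-5-(2-methylbut-3-en-2-yl)phenyl]acetic acid | OC(=O)Cc1cc(C(C)(C)C=C)c(OC)c(OCOC)c1OC | intermediate
10 | (4S)-4-benzyl-1,3-oxazolidin-2-one | O=C1OC[C@H](Cc2ccccc2)N1 | starting material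
11 | mixed anhydride of 9 and pivalic acid | CC(C)(C)C(=O)OC(=O)Cc1cc(C(C)(C)C=C)c(OC)c(OCOC)c1OC | intermediate (not isolated)
12 | (4S)-4-benzyl-3-{[2,4-dimethoxy-3-(methoxymethoxy)-5-(2-methylbut-3-en-2-yl)phenyl]acetyl}-1,3-oxazolidin-2-one | O=C1OC[C@H](Cc2ccccc2)N1C(=O)Cc1cc(C(C)(C)C=C)c(OC)c(OCOC)c1OC | intermediate
13 | 4-methylphenol | Cc1ccc(O)cc1 | starting material
14 | 4-methylphenyl 2,2-dimethylpropanoate | Cc1ccc(OC(=O)C(C)(C)C)cc1 | intermediate
15 | 4-(bromomethyl)phenyl 2,2-dimethylpropanoate | BrCc1ccc(OC(=O)C(C)(C)C)cc1 | intermediate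
16 | sodium (Z)-enolate of 12 | [Na+].[O-]/C(=C\c1cc(C(C)(C)C=C)c(OC)c(OCOC)c1OC)N1[C@@H](Cc2ccccc2)COC1=O | intermediate (not isolated)
17 | (4S)-4-benzyl-3-{(2S)-2-[2,4-dimethoxy-3-(methoxymethoxy)-5-(2-methylbut-3-en-2-yl)phenyl]-3-[4-(2,2-dimethylpropanoyloxy)phenyl]propanoyl}-1,3-oxazolidin-2-one | O=C1OC[C@H](Cc2ccccc2)N1C(=O)[C@@H](Cc1ccc(OC(=O)C(C)(C)C)cc1)c1cc(C(C)(C)C=C)c(OC)c(OCOC)c1OC | intermediate
18 | 4-{(2S)-2-[2,4-dimethoxy-3-(methoxymethoxy)-5-(2-methylbut-3-en-2-yl)phenyl]-3-hydroxypropyl}phenol | OC[C@@H](Cc1ccc(O)cc1)c1cc(C(C)(C)C=C)c(OC)c(OCOC)c1OC | intermediate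
19 | 4-{(2S)-2-[2,4-dimethoxy-3-(methoxymethoxy)-5-(2-methylbut-3-en-2-yl)phenyl]-3-hydroxypropyl}-4-hydroperoxycyclohexa-2,5-dien-1-one | OC[C@@H](CC1(OO)C=CC(=O)C=C1)c1cc(C(C)(C)C=C)c(OC)c(OCOC)c1OC | intermediate (not isolated)
20 | 4-{(2S)-2-[2,4-dimethoxy-3-(methoxymethoxy)-5-(2-methylbut-3-en-2-yl)phenyl]-3-hydroxypropyl}-4-hydroxycyclohexa-2,5-dien-1-one | OC[C@@H](CC1(O)C=CC(=O)C=C1)c1cc(C(C)(C)C=C)c(OC)c(OCOC)c1OC | intermediate
21 | (3S)-3-[2,4-dimethoxy-3-(methoxymethoxy)-5-(2-methylbut-3-en-2-yl)phenyl]-4a-hydroxy-2,3,4,4a,8,8a-hexahydro-7H-chromen-7-one, cis-fused, both ring-fusion diastereomers | O=C1C=CC2(O)C[C@H](COC2C1)c1cc(C(C)(C)C=C)c(OC)c(OCOC)c1OC | intermediate (not isolated)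
22 | (3S)-3-[2,4-dimethoxy-3-(methoxymethoxy)-5-(2-methylbut-3-en-2-yl)phenyl]-3,4-dihydro-2H-chromen-7-ol | C=CC(C)(C)c1cc([C@H]2COc3cc(O)ccc3C2)c(OC)c(OCOC)c1OC | intermediate (not isolated)
23 | (3S)-3-[3-hydroxy-2,4-dimethoxy-5-(2-methylbut-3-en-2-yl)phenyl]-3,4-dihydro-2H-chromen-7-ol | C=CC(C)(C)c1cc([C@H]2COc3cc(O)ccc3C2)c(OC)c(O)c1OC | target

**Step count and risks**

Total steps: 12. Longest linear sequence: 10 (steps 1–6 and 9–12; steps 7 and 8 make the ring A bromide).

Steps most likely to fail: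

1. Step 12. The cascade may stall at the bicyclic adduct because ionisation of the tertiary 4a-hydroxyl is slow. The protonated quinol may instead undergo a 1,2-alkyl shift (dienone–phenol rearrangement), or the acid may isomerise the 1,1-dimethylallyl group. The fallback forms the same O1–C8a bond by palladium-catalysed intramolecular C–O coupling of an aryl bromide and sets out from imide 12. Commercial 3-bromo-4-methylphenol is silylated (i-Pr3SiCl, imidazole, DMF) to (3-bromo-4-methylphenoxy)tri(propan-2-yl)silane F1 and brominated (NBS, AIBN, PhCF3) to [3-bromo-4-(bromomethyl)phenoxy]tri(propan-2-yl)silane F2. Evans alkylation of 12 with F2 under the conditions of step 9 should give the (2S)-configured bromoaryl imide F3, and LiBH4/MeOH in THF should reduce it to the (2S)-bromo alcohol F4. Pd(OAc)2 with 2-(di-tert-butylphosphino)-1,1'-binaphthyl and Cs2CO3 in toluene at 70 °C (Buchwald–Hartwig-type etherification) should then close ring C to the 7-silyloxy chroman F5. Bu4NF in THF removes the silyl group and the route is rejoined at 22, which methanolic HCl converts into 23 as in the second stage of step 12.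

2. Step 11. Chemoselectivity may be lost through attack of the oxidant on the electron-rich ring B or the vinyl group, and reduction of the hydroperoxide may be incomplete. The fallback uses a two-electron iodine oxidation with water as the nucleophile after masking the primary alcohol, which would otherwise attack C4a and give a spiro ether. It sets out from 18. Both hydroxyls are silylated (t-BuMe2SiCl, imidazole, DMF) to the bis-silyl ether F6, and K2CO3 in MeOH should free only the phenol to give the mono-silyl ether F7. PhI(OAc)2 in MeCN/H2O at 0 °C should give the para-quinol silyl ether F8, and HF·pyridine in THF returns the route to 20.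

3. Step 3. Regiocontrol may be lost through σ–π–σ isomerisation of the allylpalladium intermediate, which would give the linear prenyl arene, and slow reductive elimination at the tertiary carbon may lead to protodebromination. The fallback builds the quaternary carbon by enolate arylation and sets out from bromide 3. Coupling with the lithium enolate of methyl isobutyrate (LiNCy2, Pd(dba)2, P(t-Bu)3, toluene, 23 °C) should give methyl 2-[2,4-dimethoxy-3-(methoxymethoxy)phenyl]-2-methylpropanoate F9. i-Bu2AlH in CH2Cl2 at −78 °C should reduce it to 2-[2,4-dimethoxy-3-(methoxymethoxy)phenyl]-2-methylpropanal F10, and Wittig methylenation (Ph3PCH3Br, KOt-Bu, THF) returns the route to 5.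

**Further compounds**

F1 | step 12 | (3-bromo-4-methylphenoxy)tri(propan-2-yl)silane | Cc1ccc(O[Si](C(C)C)(C(C)C)C(C)C)cc1Br
F2 | step 12 | [3-bromo-4-(bromomethyl)phenoxy]tri(propan-2-yl)silane | BrCc1ccc(O[Si](C(C)C)(C(C)C)C(C)C)cc1Br
F3 | step 12 | (4S)-4-benzyl-3-{(2S)-3-[2-bromo-4-(triisopropylsilyloxy)phenyl]-2-[2,4-dimethoxy-3-(methoxymethoxy)-5-(2-methylbut-3-en-2-yl)phenyl]propanoyl}-1,3-oxazolidin-2-one | O=C1OC[C@H](Cc2ccccc2)N1C(=O)[C@@H](Cc1ccc(O[Si](C(C)C)(C(C)C)C(C)C)cc1Br)c1cc(C(C)(C)C=C)c(OC)c(OCOC)c1OC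
F4 | step 12 | (2S)-3-[2-bromo-4-(triisopropylsilyloxy)phenyl]-2-[2,4-dimethoxy-3-(methoxymethoxy)-5-(2-methylbut-3-en-2-yl)phenyl]propan-1-ol | OC[C@@H](Cc1ccc(O[Si](C(C)C)(C(C)C)C(C)C)cc1Br)c1cc(C(C)(C)C=C)c(OC)c(OCOC)c1OC
F5 | step 12 | {[(3S)-3-[2,4-dimethoxy-3-(methoxymethoxy)-5-(2-methylbut-3-en-2-yl)phenyl]-3,4-dihydro-2H-chromen-7-yl]oxy}tri(propan-2-yl)silane | C=CC(C)(C)c1cc([C@H]2COc3cc(O[Si](C(C)C)(C(C)C)C(C)C)ccc3C2)c(OC)c(OCOC)c1OC
F6 | step 11 | bis(tert-butyldimethylsilyl) ether of 18 | CC(C)(C)[Si](C)(C)OC[C@@H](Cc1ccc(O[Si](C)(C)C(C)(C)C)cc1)c1cc(C(C)(C)C=C)c(OC)c(OCOC)c1OC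
F7 | step 11 | 4-{(2S)-3-(tert-butyldimethylsilyloxy)-2-[2,4-dimethoxy-3-(methoxymethoxy)-5-(2-methylbut-3-en-2-yl)phenyl]propyl}phenol | CC(C)(C)[Si](C)(C)OC[C@@H](Cc1ccc(O)cc1)c1cc(C(C)(C)C=C)c(OC)c(OCOC)c1OC
F8 | step 11 | 4-{(2S)-3-(tert-butyldimethylsilyloxy)-2-[2,4-dimethoxy-3-(methoxymethoxy)-5-(2-methylbut-3-en-2-yl)phenyl]propyl}-4-hydroxycyclohexa-2,5-dien-1-one | CC(C)(C)[Si](C)(C)OC[C@@H](CC1(O)C=CC(=O)C=C1)c1cc(C(C)(C)C=C)c(OC)c(OCOC)c1OC
F9 | step 3 | methyl 2-[2,4-dimethoxy-3-(methoxymethoxy)phenyl]-2-methylpropanoate | COC(=O)C(C)(C)c1ccc(OC)c(OCOC)c1OC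
F10 | step 3 | 2-[2,4-dimethoxy-3-(methoxymethoxy)phenyl]-2-methylpropanal | O=CC(C)(C)c1ccc(OC)c(OCOC)c1OC
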